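**Retrosynthetic overview**
1. The C8 methacrylate and the C10 tertiary acetate go on last. Before that, the ten-membered ring is closed by a nickel/chromium-catalysed alkenyl iodide–aldehyde coupling (C7–C8, sets C8) of an acyclic 4-iodobutenolide aldehyde.
2. C5–C6 (sets C6) comes from a nickel-catalysed enantioconvergent reductive coupling of a Z-alkenyl iodide (C1–C5, C8–C10) with a racemic 5-bromo-4-chlorobutenolide (C6, C7, C11–C13).
3. The alkenyl iodide comes from enolate allylation (C2–C3) of a C8-acetal α-hydroxy ketone with a Z-iodoallyl bromide. The ketone is made by a copper bis(oxazoline) Mukaiyama aldol on butane-2,3-dione (sets C10); the bromide by carbomagnesiation–iodination of propargyl alcohol (fixes the 4Z alkene).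
4. The bromobutenolide comes from tetronic acid: Vilsmeier chloroformylation (C13 and the C7 chloride), reduction, acetylation, then bromination at C6 through the silyloxyfuran.
5. Ring order: the butenolide ring is preformed (tetronic acid); the ten-membered carbocycle is formed last. Atom labels are germacrane numbers: C1 ketone, C4=C5 alkene, C6 lactone CH–O, C7=C11 butenolide alkene, C8 ester carbinol, C10 acetate carbon, C12 lactone C=O, C13 CH2OAc.

Assumption: the absolute sense of induction of the chiral catalyst in step 4 is taken from the closest precedent; if it proves reversed, the enantiomeric ligand is used. The ligand enantiomers in steps 12 and 15 are the ones that give the configurations drawn.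

**Route**

Step 1
Reactants: 1 prop-2-yn-1-ol
Product: 3 (Z)-3-iodo-2-methylprop-2-en-1-ol, via alkenylmagnesium alkoxide 2 (not isolated)
Conditions: MeMgBr (2.2 equiv), copper iodide CuI (10 mol%), THF, −20 °C to rt; then iodine, −78 to 0 °C; aq. NH4Cl
Reagents that add atoms: methylmagnesium bromide C[Mg]Br; iodine [I][I]
Why: Copper-catalysed anti-carbomagnesiation of the propargylic alkoxide (Duboudin-type) puts magnesium on the terminal carbon cis to the CH2O group through a five-membered chelate, and iodinolysis with retention gives only the Z iodide that becomes the C4=C5 alkene.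

Step 2
Reactants: 3 (Z)-3-iodo-2-methylprop-2-en-1-ol
Product: 4 (Z)-3-bromo-1-iodo-2-methylprop-1-ene
Conditions: CBr4, PPh3, CH2Cl2, 0 °C
Reagents that add atoms: carbon tetrabromide BrC(Br)(Br)Br
Why: Appel bromination converts the primary allylic alcohol into the bromide under neutral conditions without touching the alkenyl iodide or its geometry.

Step 3
Reactants: 5 S-ethyl ethanethioate
Product: 7 [1-(ethylsulfanyl)ethenyl]oxy(trimethyl)silane, via lithium thioester enolate 6 (not isolated)
Conditions: LiN(iPr)2, THF, −78 °C; then TMSCl, −78 °C to rt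
Reagents that add atoms: chlorotrimethylsilane C[Si](C)(C)Cl
Why: Kinetic deprotonation and O-silylation (silyl ketene thioacetal formation) give the enolsilane needed for the Mukaiyama aldol.

Step 4
Reactants: 7 [1-(ethylsulfanyl)ethenyl]oxy(trimethyl)silane; 8 butane-2,3-dione
Product: 10 S-ethyl (3S)-3-hydroxy-3-methyl-4-oxopentanethioate, via silyl ether 9 (not isolated)
Conditions: Cu(OTf)2 (10 mol%), (S,S)-2,2'-(propane-2,2-diyl)bis(4-tert-butyl-4,5-dihydrooxazole) (11 mol%), THF, −78 °C; then 1 M HCl, THF, 0 °C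
Reagents that add atoms: none
Why: Catalytic enantioselective Mukaiyama aldol in which the diketone chelates square-planar divalent copper and the enolsilane attacks the open face of one of the two equivalent carbonyl groups, setting the tertiary carbinol (C10) as S as in the known pyruvate and 1,2-diketone additions, before mild acid removes the transferred silyl group.

Step 5
Reactants: 10 S-ethyl (3S)-3-hydroxy-3-methyl-4-oxopentanethioate
Product: 11 (3S)-3-hydroxy-3-methyl-4-oxopentanal
Conditions: Et3SiH, 10% Pd on carbon (5 mol%), acetone, rt; used crude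
Reagents that add atoms: none
Why: Fukuyama reduction (palladium inserts into the acyl–sulfur bond and the silane delivers hydride) stops at the aldehyde and leaves the ketone, the tertiary alcohol and C10 untouched.

Step 6
Reactants: 11 (3S)-3-hydroxy-3-methyl-4-oxopentanal
Product: 12 (3S)-3-hydroxy-5,5-dimethoxy-3-methylpentan-2-one
Conditions: HC(OMe)3, PPTS (5 mol%), MeOH, 0 °C to rt
Reagents that add atoms: trimethyl orthoformate COC(OC)OC; methanol CO
Why: Acid-catalysed acetalisation is selective for the aldehyde over the hindered ketone next to the quaternary carbon and masks C8 for the base and nickel steps that follow.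

Step 7
Reactants: 12 (3S)-3-hydroxy-5,5-dimethoxy-3-methylpentan-2-one; 4 (Z)-3-bromo-1-iodo-2-methylprop-1-ene
Product: 14 (3S,7Z)-3-hydroxy-8-iodo-1,1-dimethoxy-3,7-dimethyloct-7-en-4-one, via dilithium alkoxide enolate 13 (not isolated)
Conditions: LiN(iPr)2 (2.2 equiv), THF, −78 °C; then 4 (0.8 equiv), DMPU, −78 to −40 °C; aq. NH4Cl
Reagents that add atoms: none
Why: Enolate alkylation in which the methyl group (C2) is the only enolisable position of the alkoxide ketone, so SN2 displacement of the allylic bromide forms C2–C3 without changing the Z iodoalkene or C10.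

Step 8
Reactants: 15 4-hydroxyfuran-2(5H)-one (tetronic acid)
Product: 17 4-chloro-2-oxo-2,5-dihydrofuran-3-carbaldehyde, via iminium chloride 16 (not isolated)
Conditions: POCl3 (2.5 equiv), DMF (3 equiv), 1,2-dichloroethane, 0 to 60 °C; then ice, aq. NaOAc
Reagents that add atoms: N,N-dimethylformamide CN(C)C=O; phosphoryl chloride O=P(Cl)(Cl)Cl; water O
Why: Vilsmeier–Haack haloformylation of the cyclic β-keto ester formylates the nucleophilic C3 (future C11, new carbon C13) and replaces the enol OH by chloride, as with 4-hydroxycoumarins, and hydrolysis of the iminium salt frees the aldehyde.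

Step 9
Reactants: 17 4-chloro-2-oxo-2,5-dihydrofuran-3-carbaldehyde
Product: 18 4-chloro-3-(hydroxymethyl)furan-2(5H)-one
Conditions: NaBH4, CeCl3·7H2O, MeOH, −40 °C
Reagents that add atoms: none
Why: Luche reduction gives 1,2-reduction of the β-chlorovinyl aldehyde and avoids conjugate hydride attack with loss of chloride.

Step 10
Reactants: 18 4-chloro-3-(hydroxymethyl)furan-2(5H)-one
Product: 19 (4-chloro-2-oxo-2,5-dihydrofuran-3-yl)methyl acetate
Conditions: Ac2O, pyridine, DMAP (5 mol%), CH2Cl2, 0 °C
Reagents that add atoms: acetic anhydride CC(=O)OC(C)=O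
Why: DMAP-catalysed acetylation of the primary alcohol installs the C13 acetate of the target.

Step 11
Reactants: 19 (4-chloro-2-oxo-2,5-dihydrofuran-3-yl)methyl acetate
Product: 21 (5-bromo-4-chloro-2-oxo-2,5-dihydrofuran-3-yl)methyl acetate (racemic), via silyloxyfuran 20 (not isolated)
Conditions: TMSOTf, Et3N, CH2Cl2, 0 °C; then NBS, −78 °C; non-aqueous work-up, used at once
Reagents that add atoms: N-bromosuccinimide O=C1CCC(=O)N1Br
Why: Soft enolisation to the 2-silyloxyfuran followed by electrophilic bromination at its only free α position (C6) gives the γ-bromobutenolide regioselectively, which a radical bromination could not guarantee against the acetoxymethyl group.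

Step 12
Reactants: 14 (3S,7Z)-3-hydroxy-8-iodo-1,1-dimethoxy-3,7-dimethyloct-7-en-4-one; 21 (5-bromo-4-chloro-2-oxo-2,5-dihydrofuran-3-yl)methyl acetate (racemic)
Product: 22 [(5R)-4-chloro-5-[(1Z,6S)-6-hydroxy-8,8-dimethoxy-2,6-dimethyl-5-oxooct-1-en-1-yl]-2-oxo-2,5-dihydrofuran-3-yl]methyl acetate
Conditions: NiBr2(dme) (10 mol%), 2,2'-(cyclopropane-1,1-diyl)bis(cis-3a,8a-dihydro-8H-indeno[1,2-d]oxazole) (12 mol%, the antipode that furnishes 22), Mn powder (3 equiv), NaI (0.5 equiv), DMA, 0 °C; 21 (1.5 equiv)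
Reagents that add atoms: none
Why: Proposed new method: nickel-catalysed enantioconvergent reductive cross-coupling of an alkenyl iodide with a racemic γ-bromobutenolide, in which zerovalent nickel bearing the chiral bis(oxazoline) inserts into the C5–iodine bond with retention of the Z geometry, a monovalent nickel species abstracts bromine from 21 to give the planar, oxygen- and carbonyl-stabilised 2-oxo-2,5-dihydrofuran-5-yl radical, this radical is captured at its unsubstituted γ terminus (the α terminus C11 is fully substituted) by the alkenylnickel species, and reductive elimination from trivalent nickel forms C5–C6 while the ligand selects the radical face so that both enantiomers of 21 converge on 6R, with Mn turning the cycle over; the closest known reactions are the nickel-catalysed asymmetric reductive couplings of alkenyl bromides with racemic benzylic chlorides and the reductive C-glycosylations of glycosyl bromides.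

Step 13
Reactants: 22 [(5R)-4-chloro-5-[(1Z,6S)-6-hydroxy-8,8-dimethoxy-2,6-dimethyl-5-oxooct-1-en-1-yl]-2-oxo-2,5-dihydrofuran-3-yl]methyl acetate
Product: 23 [(5R)-5-[(1Z,6S)-6-hydroxy-8,8-dimethoxy-2,6-dimethyl-5-oxooct-1-en-1-yl]-4-iodo-2-oxo-2,5-dihydrofuran-3-yl]methyl acetate
Conditions: NaI (10 equiv), AcOH (2 equiv), MeCN, 50 °C, dark
Reagents that add atoms: sodium iodide [Na+].[I-]
Why: Vinylogous Finkelstein reaction (acid-assisted conjugate addition of iodide at the β-carbon of the butenolide and loss of chloride, driven by excess NaI) gives the iodide needed for nickel insertion without disturbing C6, the acetal or the acetate.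

Step 14
Reactants: 23 [(5R)-5-[(1Z,6S)-6-hydroxy-8,8-dimethoxy-2,6-dimethyl-5-oxooct-1-en-1-yl]-4-iodo-2-oxo-2,5-dihydrofuran-3-yl]methyl acetate
Product: 24 [(5R)-5-[(1Z,6S)-6-hydroxy-2,6-dimethyl-5,8-dioxooct-1-en-1-yl]-4-iodo-2-oxo-2,5-dihydrofuran-3-yl]methyl acetate
Conditions: PPTS (20 mol%), acetone/H2O (10:1), 40 °C
Reagents that add atoms: water O
Why: Mild acid-catalysed acetal hydrolysis frees the C8 aldehyde at a pH at which the tertiary alcohol, the acetate and the butenolide are stable.

Step 15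
Reactants: 24 [(5R)-5-[(1Z,6S)-6-hydroxy-2,6-dimethyl-5,8-dioxooct-1-en-1-yl]-4-iodo-2-oxo-2,5-dihydrofuran-3-yl]methyl acetate
Product: 26 [(4S,6S,10Z,11aR)-4,6-dihydroxy-6,10-dimethyl-2,7-dioxo-2,4,5,6,7,8,9,11a-octahydrocyclodeca[b]furan-3-yl]methyl acetate, via trimethylsilyl ether 25 (not isolated)
Conditions: CrCl2 (15 mol%), N-[2-(4-isopropyl-4,5-dihydrooxazol-2-yl)-6-methylphenyl]methanesulfonamide (17 mol%, enantiomer chosen for the 8S configuration), Et3N (30 mol%), NiCl2(2,9-dimethyl-1,10-phenanthroline) (3 mol%), Mn powder (2 equiv), LiCl, TMSCl (2 equiv), MeCN/THF, rt, syringe pump to 2 mM; then 0.5 M HCl, THF, 0 °C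
Reagents that add atoms: none
Why: Catalytic asymmetric Nozaki–Hiyama–Kishi macrocyclisation in which zerovalent nickel inserts into the activated C7–iodine bond, transmetalation gives an alkenyl species of trivalent chromium that adds to the aldehyde and not to the ketone, closing the ten-membered ring, and the chiral sulfonamide on chromium directs attack to the aldehyde face that gives the 8S alcohol.

Step 16
Reactants: 26 [(4S,6S,10Z,11aR)-4,6-dihydroxy-6,10-dimethyl-2,7-dioxo-2,4,5,6,7,8,9,11a-octahydrocyclodeca[b]furan-3-yl]methyl acetate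
Product: 27 (4S,6S,10Z,11aR)-3-(acetoxymethyl)-6-hydroxy-6,10-dimethyl-2,7-dioxo-2,4,5,6,7,8,9,11a-octahydrocyclodeca[b]furan-4-yl 2-methylprop-2-enoate
Conditions: methacryloyl chloride, Et3N, DMAP (10 mol%), CH2Cl2, −20 °C
Reagents that add atoms: methacryloyl chloride C=C(C)C(=O)Cl
Why: DMAP-catalysed acylation esterifies the secondary allylic C8 alcohol selectively because the tertiary α-ketol OH at C10 is far less reactive, and the cold, weakly basic medium does not epimerise C6.

Step 17
Reactants: 27 (4S,6S,10Z,11aR)-3-(acetoxymethyl)-6-hydroxy-6,10-dimethyl-2,7-dioxo-2,4,5,6,7,8,9,11a-octahydrocyclodeca[b]furan-4-yl 2-methylprop-2-enoate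
Product: 28 (4S,6S,10Z,11aR)-6-acetoxy-3-(acetoxymethyl)-6,10-dimethyl-2,7-dioxo-2,4,5,6,7,8,9,11a-octahydrocyclodeca[b]furan-4-yl 2-methylprop-2-enoate (CNP0115165.3)
Conditions: Ac2O, Sc(OTf)3 (5 mol%), MeCN, −20 °C
Reagents that add atoms: acetic anhydride CC(=O)OC(C)=O
Why: Lewis-acid-catalysed acetylation with Sc(OTf)3 acylates hindered tertiary alcohols at low temperature without base, which avoids epimerisation at C6 and ketol or retro-aldol side reactions.

**Compound list**
1 | prop-2-yn-1-ol | C#CCO | starting material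
2 | bromomagnesium (Z)-3-(bromomagnesio)-2-methylprop-2-en-1-olate | Br[Mg]OC/C(C)=C\[Mg]Br | intermediate
3 | (Z)-3-iodo-2-methylprop-2-en-1-ol | OC/C(C)=C\I | intermediate
4 | (Z)-3-bromo-1-iodo-2-methylprop-1-ene | BrC/C(C)=C\I | intermediate
5 | S-ethyl ethanethioate | CCSC(C)=O | starting material
6 | lithium 1-(ethylsulfanyl)ethen-1-olate | [Li+].[O-]C(=C)SCC | intermediate
7 | [1-(ethylsulfanyl)ethenyl]oxy(trimethyl)silane | C=C(O[Si](C)(C)C)SCC | intermediate
8 | butane-2,3-dione | CC(=O)C(C)=O | starting material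
9 | S-ethyl (3S)-3-methyl-4-oxo-3-(trimethylsilyloxy)pentanethioate | CCSC(=O)C[C@](C)(O[Si](C)(C)C)C(C)=O | intermediate
10 | S-ethyl (3S)-3-hydroxy-3-methyl-4-oxopentanethioate | CCSC(=O)C[C@](C)(O)C(C)=O | intermediate
11 | (3S)-3-hydroxy-3-methyl-4-oxopentanal | O=CC[C@](C)(O)C(C)=O | intermediate
12 | (3S)-3-hydroxy-5,5-dimethoxy-3-methylpentan-2-one | COC(OC)C[C@](C)(O)C(C)=O | intermediate
13 | dilithium (3S)-5,5-dimethoxy-3-methylpent-1-ene-2,3-bis(olate) | [Li+].[Li+].COC(OC)C[C@](C)([O-])C(=C)[O-] | intermediate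
14 | (3S,7Z)-3-hydroxy-8-iodo-1,1-dimethoxy-3,7-dimethyloct-7-en-4-one | COC(OC)C[C@](C)(O)C(=O)CC/C(C)=C\I | intermediate
15 | 4-hydroxyfuran-2(5H)-one (tetronic acid) | OC1=CC(=O)OC1 | starting material
16 | N-[(4-chloro-2-oxo-2,5-dihydrofuran-3-yl)methylidene]-N-methylmethanaminium chloride | C[N+](C)=CC1=C(Cl)COC1=O.[Cl-] | intermediate
17 | 4-chloro-2-oxo-2,5-dihydrofuran-3-carbaldehyde | O=CC1=C(Cl)COC1=O | intermediate
18 | 4-chloro-3-(hydroxymethyl)furan-2(5H)-one | OCC1=C(Cl)COC1=O | intermediate
19 | (4-chloro-2-oxo-2,5-dihydrofuran-3-yl)methyl acetate | CC(=O)OCC1=C(Cl)COC1=O | intermediate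
20 | [4-chloro-2-(trimethylsilyloxy)furan-3-yl]methyl acetate | CC(=O)OCc1c(Cl)coc1O[Si](C)(C)C | intermediate
21 | (5-bromo-4-chloro-2-oxo-2,5-dihydrofuran-3-yl)methyl acetate (racemic) | CC(=O)OCC1=C(Cl)C(Br)OC1=O | intermediate
22 | [(5R)-4-chloro-5-[(1Z,6S)-6-hydroxy-8,8-dimethoxy-2,6-dimethyl-5-oxooct-1-en-1-yl]-2-oxo-2,5-dihydrofuran-3-yl]methyl acetate | COC(OC)C[C@](C)(O)C(=O)CC/C(C)=C\[C@H]1OC(=O)C(COC(C)=O)=C1Cl | intermediate
23 | [(5R)-5-[(1Z,6S)-6-hydroxy-8,8-dimethoxy-2,6-dimethyl-5-oxooct-1-en-1-yl]-4-iodo-2-oxo-2,5-dihydrofuran-3-yl]methyl acetate | COC(OC)C[C@](C)(O)C(=O)CC/C(C)=C\[C@H]1OC(=O)C(COC(C)=O)=C1I | intermediate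
24 | [(5R)-5-[(1Z,6S)-6-hydroxy-2,6-dimethyl-5,8-dioxooct-1-en-1-yl]-4-iodo-2-oxo-2,5-dihydrofuran-3-yl]methyl acetate | O=CC[C@](C)(O)C(=O)CC/C(C)=C\[C@H]1OC(=O)C(COC(C)=O)=C1I | intermediate
25 | [(4S,6S,10Z,11aR)-6-hydroxy-6,10-dimethyl-2,7-dioxo-4-(trimethylsilyloxy)-2,4,5,6,7,8,9,11a-octahydrocyclodeca[b]furan-3-yl]methyl acetate | C[Si](C)(C)O[C@H]1C[C@](C)(O)C(=O)CC/C(C)=C\[C@H]2OC(=O)C(COC(C)=O)=C12 | intermediate
26 | [(4S,6S,10Z,11aR)-4,6-dihydroxy-6,10-dimethyl-2,7-dioxo-2,4,5,6,7,8,9,11a-octahydrocyclodeca[b]furan-3-yl]methyl acetate | O[C@H]1C[C@](C)(O)C(=O)CC/C(C)=C\[C@H]2OC(=O)C(COC(C)=O)=C12 | intermediate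
27 | (4S,6S,10Z,11aR)-3-(acetoxymethyl)-6-hydroxy-6,10-dimethyl-2,7-dioxo-2,4,5,6,7,8,9,11a-octahydrocyclodeca[b]furan-4-yl 2-methylprop-2-enoate | C=C(C)C(=O)O[C@H]1C[C@](C)(O)C(=O)CC/C(C)=C\[C@H]2OC(=O)C(COC(C)=O)=C12 | intermediate
28 | (4S,6S,10Z,11aR)-6-acetoxy-3-(acetoxymethyl)-6,10-dimethyl-2,7-dioxo-2,4,5,6,7,8,9,11a-octahydrocyclodeca[b]furan-4-yl 2-methylprop-2-enoate (germacrane labels 6R,8S,10S,4Z) | C=C(C)C(=O)O[C@H]1C[C@](C)(OC(C)=O)C(=O)CC/C(C)=C\[C@H]2OC(=O)C(COC(C)=O)=C12 | target

**Step count**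
Total steps: 17. Longest linear sequence: 11 steps (5 to 28 through steps 3, 4, 5, 6, 7, 12, 13, 14, 15, 16, 17).

**Three steps most likely to fail, with fallbacks**

Step 12 (the proposed new coupling). The risks are homocoupling of 14, reduction of 21, and low facial control at C6. The fallback uses known chemistry and sets out from 21 and 14. Bromide 21 is hydrolysed (H2O, acetone, NaHCO3, 0 °C) to the pseudo-acid (4-chloro-5-hydroxy-2-oxo-2,5-dihydrofuran-3-yl)methyl acetate F1. Trimethylsilyldiazomethane in MeOH/toluene opens F1 to the aldehyde ester methyl (2E)-2-(acetoxymethyl)-3-chloro-4-oxobut-2-enoate F2. An asymmetric Nozaki–Hiyama–Kishi coupling of 14 with F2 follows (CrCl2 and the sulfonamide ligand of step 15 in stoichiometric amount, Et3N, NiCl2 catalyst, THF/MeCN), with the ligand enantiomer chosen here for the required face of F2; the alkenyl chloride is inert. It gives the hydroxy ester methyl (2E,4R,5Z,10S)-2-(acetoxymethyl)-3-chloro-4,10-dihydroxy-12,12-dimethoxy-6,10-dimethyl-9-oxododeca-2,5-dienoate F3, whose new alcohol is cis to the ester and lactonises on work-up with PPTS. The fallback comes back to the route at 22.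

Step 13 (chloride-to-iodide exchange at a hindered, fully substituted β-carbon). The exchange may stall or ionise the allylic acetate. The fallback sets out from 22. Pd(PPh3)4-catalysed stannylation with hexamethylditin in dioxane at 80 °C gives [(5R)-5-[(1Z,6S)-6-hydroxy-8,8-dimethoxy-2,6-dimethyl-5-oxooct-1-en-1-yl]-2-oxo-4-(trimethylstannyl)-2,5-dihydrofuran-3-yl]methyl acetate F4. Iododestannylation with iodine in CH2Cl2 at 0 °C then comes back to the route at 23.

Step 15 (ten-membered ring closure with catalyst control at C8). The risks are slow cyclisation, protodeiodination, and a mismatch between ligand and substrate. The fallback sets out from 24 and separates ring closure from stereocontrol. The classical stoichiometric protocol (CrCl2, 6 equiv, NiCl2, 1 mol%, DMSO/THF, high dilution, no chiral ligand) closes the ring to 26 mixed with its C8 epimer [(4R,6S,10Z,11aR)-4,6-dihydroxy-6,10-dimethyl-2,7-dioxo-2,4,5,6,7,8,9,11a-octahydrocyclodeca[b]furan-3-yl]methyl acetate F5. Dess–Martin oxidation of the mixture gives the single ketone [(6S,10Z,11aR)-6-hydroxy-6,10-dimethyl-2,4,7-trioxo-2,4,5,6,7,8,9,11a-octahydrocyclodeca[b]furan-3-yl]methyl acetate F6. Hydroxyl-directed reduction with Me4NBH(OAc)3 in MeCN/AcOH at −30 °C (Evans–Saksena) delivers hydride internally from the C10-bound borate and gives the 1,3-anti diol, which is the 8S,10S relationship of the target. The fallback comes back to the route at 26.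

**Further compounds**
F1 | step 12 | (4-chloro-5-hydroxy-2-oxo-2,5-dihydrofuran-3-yl)methyl acetate (racemic) | CC(=O)OCC1=C(Cl)C(O)OC1=O
F2 | step 12 | methyl (2E)-2-(acetoxymethyl)-3-chloro-4-oxobut-2-enoate | O=C/C(Cl)=C(/COC(C)=O)C(=O)OC
F3 | step 12 | methyl (2E,4R,5Z,10S)-2-(acetoxymethyl)-3-chloro-4,10-dihydroxy-12,12-dimethoxy-6,10-dimethyl-9-oxododeca-2,5-dienoate | COC(OC)C[C@](C)(O)C(=O)CC/C(C)=C\[C@@H](O)/C(Cl)=C(/COC(C)=O)C(=O)OC
F4 | step 13 | [(5R)-5-[(1Z,6S)-6-hydroxy-8,8-dimethoxy-2,6-dimethyl-5-oxooct-1-en-1-yl]-2-oxo-4-(trimethylstannyl)-2,5-dihydrofuran-3-yl]methyl acetate | COC(OC)C[C@](C)(O)C(=O)CC/C(C)=C\[C@H]1OC(=O)C(COC(C)=O)=C1[Sn](C)(C)C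
F5 | step 15 | [(4R,6S,10Z,11aR)-4,6-dihydroxy-6,10-dimethyl-2,7-dioxo-2,4,5,6,7,8,9,11a-octahydrocyclodeca[b]furan-3-yl]methyl acetate | O[C@@H]1C[C@](C)(O)C(=O)CC/C(C)=C\[C@H]2OC(=O)C(COC(C)=O)=C12
F6 | step 15 | [(6S,10Z,11aR)-6-hydroxy-6,10-dimethyl-2,4,7-trioxo-2,4,5,6,7,8,9,11a-octahydrocyclodeca[b]furan-3-yl]methyl acetate | O=C1C[C@](C)(O)C(=O)CC/C(C)=C\[C@H]2OC(=O)C(COC(C)=O)=C12
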